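**Plan**

- Cuts, in retrosynthetic order: the O6–angeloyl bond; C14=C15 and C12=C13 (two Wittig steps back to an 8α,12-lactol); C8–O (back to a Δ7-en-6-one); the ring-fusion bond C5–C10; C8–C9 (retro-oxy-Cope); C6–C7 and C1–C10 (propenyl addition, α-alkenylation of a cyclohexanone).
- Feature used: C5–C10 joins C5, which is α to the C6 oxygen, to the methyl-bearing quaternary C10. Cutting it opens rings A and B into one ten-membered ring (C1–C10) with a C6 ketone and an (E)-C1=C10 alkene.
- Forward: a cyclohexanone (C1–C6) is alkenylated and propenylated, then ring-expanded by anionic oxy-Cope. One transannular C5–C10 bond then closes rings A and B together; the C8 oxygen, the 6α-hydroxyl, the diene and the angelate follow.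
- C8 is carried as CH–CH3 through the ring closure, so no leaving group sits β to the ketone. Its oxygen is added afterwards by enone epoxidation and reductive opening.
- Stereochemistry: C1 is set by a nickel-catalysed enantioconvergent alkenylation and relayed to C9 by the chair oxy-Cope; C9 controls C10 and C5 in the transannular step. 8α-O comes from α-face epoxidation, 6α-OH from dissolving-metal reduction, 12E from a stabilised ylide, and the Z ester from angelic acid.

Key step: step 6

Remark on the chemistry: labdane numbering (C1–C20) and the α/β descriptors of the normal labdane series (10β-CH3, 5α-H, 9α-H) are used for all intermediates, the monocyclic ones included. Metal alkoxides and enolates that are only the deprotonated form of a numbered compound and are consumed at once carry no number, except the rearranged enolate 9.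

Step 1
Reactants: 1 pent-3-yn-1-ol
Product: 2 [(pent-3-yn-1-yloxy)methyl]benzene
Conditions: NaH, BnBr, Bu4NI (cat.), THF, 0 °C → rt
Reagents that add atoms: benzyl bromide, BrCc1ccccc1
Why: Williamson etherification of the primary alkoxide; the benzyl ether tolerates the organometallic, basic and weakly acidic steps and is removed in the dissolving-metal step 10.

Step 2
Reactants: 3 3,3-dimethylcyclohexan-1-one
Product: 5 rac-2-bromo-5,5-dimethylcyclohexan-1-one, via silyl enol ether 4 (not isolated)
Conditions: LiN(i-Pr)2, THF, −78 °C; Me3SiCl; volatiles removed; N-bromosuccinimide, THF, −78 → 0 °C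
Reagents that add atoms: N-bromosuccinimide, O=C1CCC(=O)N1Br
Why: Kinetic deprotonation takes the methylene remote from the gem-dimethyl group and bromination of the silyl enol ether puts bromine on that carbon only; the stereocentre may be racemic because step 3 is enantioconvergent.

Step 3
Reactants: 2 [(pent-3-yn-1-yloxy)methyl]benzene; 5 rac-2-bromo-5,5-dimethylcyclohexan-1-one
Product: 7 (S)-2-[(E)-5-(benzyloxy)pent-2-en-2-yl]-5,5-dimethylcyclohexan-1-one, via alkenylzirconocene chloride 6 (not isolated)
Conditions: 2, Cp2Zr(H)Cl, THF, 50 °C; then 5, NiCl2·glyme (5 mol %), 2,2′-(propane-2,2-diyl)bis(4-phenyl-4,5-dihydrooxazole) (6.5 mol %, the enantiomer that gives (S)-7), DME/THF, 10 °C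
Reagents that add atoms: none
Why: syn-Hydrozirconation, equilibrated so that zirconium sits on the methyl-bearing carbon, gives the (E)-alkenylzirconium, and the nickel/bis(oxazoline)-catalysed enantioconvergent cross-coupling of racemic secondary α-bromo ketones with alkenylzirconium reagents sets the α-stereocentre by catalyst control under base-free conditions that do not racemise the product.

Step 4
Reactants: 7 (S)-2-[(E)-5-(benzyloxy)pent-2-en-2-yl]-5,5-dimethylcyclohexan-1-one
Product: 8 (1R,2S)-2-[(E)-5-(benzyloxy)pent-2-en-2-yl]-5,5-dimethyl-1-[(E)-prop-1-en-1-yl]cyclohexan-1-ol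
Conditions: (E)-1-bromoprop-1-ene, t-BuLi (2 equiv), Et2O, −78 °C; CeCl3, THF, −78 °C; then 7, −78 °C; aq. NH4Cl
Reagents that add atoms: (E)-1-bromoprop-1-ene, C/C=C/Br
Why: Halogen–lithium exchange with retention and transmetalation to the weakly basic organocerium reagent allow 1,2-addition without enolising 7; equatorial attack, enforced by the syn-axial methyl of the gem-dimethyl group, places the propenyl group trans to the alkenyl group and so sets the carbinol centre.

Step 5
Reactants: 8 (1R,2S)-2-[(E)-5-(benzyloxy)pent-2-en-2-yl]-5,5-dimethyl-1-[(E)-prop-1-en-1-yl]cyclohexan-1-ol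
Product: 10 (3R,4S,5E)-4-[2-(benzyloxy)ethyl]-3,5,9,9-tetramethylcyclodec-5-en-1-one, via potassium enolate 9 (not isolated)
Conditions: KH, 18-crown-6, THF, 0 °C → rt; aq. NH4Cl
Reagents that add atoms: none
Why: Anionic oxy-Cope rearrangement of the trans-1,2-dialkenyl alkoxide through a chair transition state, with the ring bonds, the C17 methyl and the C11 chain all equatorial, forms C8–C9 and the (E)-C1=C10 alkene and relays the C1 configuration to C9 (S) and C8 (R).

Step 6
Reactants: 10 (3R,4S,5E)-4-[2-(benzyloxy)ethyl]-3,5,9,9-tetramethylcyclodec-5-en-1-one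
Product: 11 12-(benzyloxy)-13,14,15,16-tetranor-8βH-labdan-6-one
Conditions: (IPr)AuCl (5 mol %), AgN(SO2CF3)2 (5 mol %), toluene (0.01 M), 80 °C; IPr = 1,3-bis(2,6-diisopropylphenyl)imidazol-2-ylidene
Reagents that add atoms: none
Why: Proposed new method: the cationic monovalent gold catalyst binds the strained (E)-C1=C10 alkene and not the C6 carbonyl, the C5 enol attacks C10 in the Markovnikov sense anti to gold, and protodeauration by the proton released from the oxocarbenium ion puts hydrogen on C1; the closest known reaction type is the gold-catalysed intramolecular hydroalkylation of unactivated alkenes by simple ketones, and the bond formed is the one made in the acid-promoted germacradiene-to-eudesmane closure. Ring A closes 6-endo-trig with respect to the alkene (enol exocyclic) and ring B 6-exo-trig (enol endocyclic), both through the single C5–C10 bond. C10 is controlled by C9 and C8, because only the chair–chair folding with the C9 chain and the C8 methyl equatorial brings C5 to the face of C10 that leaves C20 cis to C11; C5 arises trans from the (E)-enol in that folding and, being α to the ketone, can also equilibrate to the trans fusion. The step needs C5–C10 bonding to win over carbonyl–ene bonding of C1 to C6, over proton loss from C10 and over reaction of the C7 enol; this is meant to be secured by a carbophilic catalyst that leaves the carbonyl unactivated, by the absence of a leaving group β to the ketone, and by reversible enolisation, since the C7 enol could only close a four-membered ring.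

Step 7
Reactants: 11 12-(benzyloxy)-13,14,15,16-tetranor-8βH-labdan-6-one
Product: 13 12-(benzyloxy)-13,14,15,16-tetranorlabd-7-en-6-one, via silyl enol ether 12 (not isolated)
Conditions: LiN(i-Pr)2, Me3SiCl, THF, −78 °C; then Pd(OAc)2, MeCN, rt
Reagents that add atoms: none
Why: Saegusa–Ito oxidation; enolisation can only go to C7, because C5 lies between two quaternary carbons and has no β-hydrogen, and β-hydride elimination from C8 gives the enone, erasing the C8 centre on purpose.

Step 8
Reactants: 13 12-(benzyloxy)-13,14,15,16-tetranorlabd-7-en-6-one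
Product: 14 12-(benzyloxy)-7α,8α-epoxy-13,14,15,16-tetranorlabdan-6-one
Conditions: H2O2 (30 % aq.), NaOH, MeOH, 0 °C → rt
Reagents that add atoms: hydrogen peroxide, OO
Why: Weitz–Scheffer nucleophilic epoxidation; hydroperoxide adds to C8 on the α face, anti to the axial C10 methyl and to the C9 side chain, which fixes the 8α-oxygen and the 8β-methyl.

Step 9
Reactants: 14 12-(benzyloxy)-7α,8α-epoxy-13,14,15,16-tetranorlabdan-6-one
Product: 15 12-(benzyloxy)-8α-hydroxy-13,14,15,16-tetranorlabdan-6-one
Conditions: SmI2, THF/MeOH, −78 °C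
Reagents that add atoms: none
Why: Two-electron reduction of the α,β-epoxy ketone breaks only the C7–O bond through the ketyl and enolate, so the tertiary 8α-hydroxyl keeps its configuration.

Step 10
Reactants: 15 12-(benzyloxy)-8α-hydroxy-13,14,15,16-tetranorlabdan-6-one
Product: 16 13,14,15,16-tetranorlabdane-6α,8α,12-triol
Conditions: Li, NH3(l), THF, t-BuOH, −78 → −33 °C; NH4Cl
Reagents that add atoms: none
Why: Dissolving-metal reduction gives the thermodynamically favoured equatorial 6α-alcohol (a 6β-hydroxyl would be syn-axial to the C4β and C10 methyls) and cleaves the benzyl ether in the same operation.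

Step 11
Reactants: 16 13,14,15,16-tetranorlabdane-6α,8α,12-triol
Product: 18 6α-hydroxy-13,14,15,16-tetranorlabdan-12,8α-olide, via lactol 17 (not isolated)
Conditions: TEMPO (cat.), PhI(OAc)2, CH2Cl2, rt
Reagents that add atoms: none
Why: Oxoammonium oxidation is selective for the primary alcohol; the aldehyde is trapped by the 8α-hydroxyl as the lactol, which is oxidised on to the γ-lactone while the hindered secondary 6α-hydroxyl is left.

Step 12
Reactants: 18 6α-hydroxy-13,14,15,16-tetranorlabdan-12,8α-olide
Product: 17 8α,12-epoxy-13,14,15,16-tetranorlabdane-6α,12-diol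
Conditions: i-Bu2AlH, CH2Cl2, −78 °C; aq. potassium sodium tartrate
Reagents that add atoms: none
Why: Partial reduction of the γ-lactone stops at the lactol because the tetrahedral aluminium alkoxide is stable at −78 °C.

Step 13
Reactants: 17 8α,12-epoxy-13,14,15,16-tetranorlabdane-6α,12-diol
Product: 19 (12E)-6α,8α-dihydroxy-15-norlabd-12-en-14-al
Conditions: Ph3P=C(CH3)CHO, PhCO2H (cat.), toluene, 100 °C
Reagents that add atoms: 2-(triphenylphosphoranylidene)propanal, CC(C=O)=P(c1ccccc1)(c1ccccc1)c1ccccc1
Why: Wittig olefination of the ring-opened hydroxy aldehyde with a stabilised ylide gives the (E)-trisubstituted enal and so sets the 12E geometry.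

Step 14
Reactants: 19 (12E)-6α,8α-dihydroxy-15-norlabd-12-en-14-al
Product: 20 (12E)-labda-12,14-diene-6α,8α-diol
Conditions: Ph3PCH3Br, KN(SiMe3)2, THF, 0 °C; then 19, −78 → 0 °C
Reagents that add atoms: methyltriphenylphosphonium bromide, C[P+](c1ccccc1)(c1ccccc1)c1ccccc1.[Br-]
Why: Wittig methylenation of the aldehyde completes the diene without touching the trisubstituted alkene, an excess of ylide allowing for the two free hydroxyls.

Step 15
Reactants: 20 (12E)-labda-12,14-diene-6α,8α-diol
Product: 21 (12E)-8α-hydroxylabda-12,14-dien-6α-yl (Z)-2-methylbut-2-enoate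
Conditions: angelic acid, 2,4,6-trichlorobenzoyl chloride, Et3N, toluene, rt; then 20, 80 °C
Reagents that add atoms: angelic acid, C/C=C(/C)C(=O)O
Why: Yamaguchi-type mixed-anhydride esterification without a nucleophilic catalyst transfers the angeloyl group without Z to E isomerisation, and the secondary 6α-hydroxyl reacts in preference to the tertiary 8α-hydroxyl.

**Compound list**

1 | pent-3-yn-1-ol | CC#CCCO | starting material
2 | [(pent-3-yn-1-yloxy)methyl]benzene | CC#CCCOCc1ccccc1 | intermediate
3 | 3,3-dimethylcyclohexan-1-one | CC1(C)CCCC(=O)C1 | starting material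
4 | [(5,5-dimethylcyclohex-1-en-1-yl)oxy]trimethylsilane | C[Si](C)(C)OC1=CCCC(C)(C)C1 | intermediate (not isolated)
5 | rac-2-bromo-5,5-dimethylcyclohexan-1-one | O=C1CC(C)(C)CCC1Br | intermediate
6 | [(E)-5-(benzyloxy)pent-2-en-2-yl]chlorobis(cyclopentadienyl)zirconium | Cl[Zr](/C(C)=C/CCOCc1ccccc1)(C1C=CC=C1)C1C=CC=C1 | intermediate (not isolated)
7 | (S)-2-[(E)-5-(benzyloxy)pent-2-en-2-yl]-5,5-dimethylcyclohexan-1-one | O=C1CC(C)(C)CC[C@H]1/C(C)=C/CCOCc2ccccc2 | intermediate
8 | (1R,2S)-2-[(E)-5-(benzyloxy)pent-2-en-2-yl]-5,5-dimethyl-1-[(E)-prop-1-en-1-yl]cyclohexan-1-ol | O[C@@]1(/C=C/C)CC(C)(C)CC[C@H]1/C(C)=C/CCOCc2ccccc2 | intermediate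
9 | potassium enolate of 10 (C6=C7 enolate, O cis to C8, ring alkenes both E) | [K+].[O-]/C1=C\[C@@H](C)[C@H](CCOCc2ccccc2)/C(C)=C/CCC(C)(C)C1 | intermediate (not isolated)
10 | (3R,4S,5E)-4-[2-(benzyloxy)ethyl]-3,5,9,9-tetramethylcyclodec-5-en-1-one | c3ccccc3COCC[C@@H]1/C(C)=C/CCC(C)(C)CC(=O)C[C@H]1C | intermediate (key-step precursor)
11 | 12-(benzyloxy)-13,14,15,16-tetranor-8βH-labdan-6-one (5α-H, 8α-CH3, 9β side chain, 10β-CH3) | c3ccccc3COCC[C@@H]1[C@@]2(C)CCCC(C)(C)[C@@H]2C(=O)C[C@H]1C | intermediate (key-step product)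
12 | 12-(benzyloxy)-6-(trimethylsilyloxy)-13,14,15,16-tetranor-8βH-labd-6-ene | c3ccccc3COCC[C@@H]1[C@@]2(C)CCCC(C)(C)[C@@H]2C(O[Si](C)(C)C)=C[C@H]1C | intermediate (not isolated)
13 | 12-(benzyloxy)-13,14,15,16-tetranorlabd-7-en-6-one | c3ccccc3COCC[C@@H]1[C@@]2(C)CCCC(C)(C)[C@@H]2C(=O)C=C1C | intermediate
14 | 12-(benzyloxy)-7α,8α-epoxy-13,14,15,16-tetranorlabdan-6-one | c3ccccc3COCC[C@@H]1[C@@]2(C)CCCC(C)(C)[C@@H]2C(=O)[C@H]4O[C@@]14C | intermediate
15 | 12-(benzyloxy)-8α-hydroxy-13,14,15,16-tetranorlabdan-6-one | c3ccccc3COCC[C@@H]1[C@@]2(C)CCCC(C)(C)[C@@H]2C(=O)C[C@@]1(C)O | intermediate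
16 | 13,14,15,16-tetranorlabdane-6α,8α,12-triol | OCC[C@@H]1[C@@]2(C)CCCC(C)(C)[C@@H]2[C@@H](O)C[C@@]1(C)O | intermediate
17 | 8α,12-epoxy-13,14,15,16-tetranorlabdane-6α,12-diol (lactol, both C12 epimers) | OC1C[C@@H]2[C@@]3(C)CCCC(C)(C)[C@@H]3[C@@H](O)C[C@@]2(C)O1 | intermediate
18 | 6α-hydroxy-13,14,15,16-tetranorlabdan-12,8α-olide | O=C1C[C@@H]2[C@@]3(C)CCCC(C)(C)[C@@H]3[C@@H](O)C[C@@]2(C)O1 | intermediate
19 | (12E)-6α,8α-dihydroxy-15-norlabd-12-en-14-al | O=C/C(C)=C/C[C@@H]1[C@@]2(C)CCCC(C)(C)[C@@H]2[C@@H](O)C[C@@]1(C)O | intermediate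
20 | (12E)-labda-12,14-diene-6α,8α-diol | C=C/C(C)=C/C[C@@H]1[C@@]2(C)CCCC(C)(C)[C@@H]2[C@@H](O)C[C@@]1(C)O | intermediate
21 | (12E)-8α-hydroxylabda-12,14-dien-6α-yl (Z)-2-methylbut-2-enoate (CNP0582767.1) | C=C/C(C)=C/C[C@@H]1[C@@]2(C)CCCC(C)(C)[C@@H]2[C@@H](OC(=O)/C(C)=C\C)C[C@@]1(C)O | target

**Step count**

Total: 15 steps. Longest linear sequence: 14 steps (3 to 21 through steps 2–15; the branch from 1 joins at step 3).

**Steps most likely to fail**

Step 6 (the proposed new method). The C5 enol is the minor tautomer, so turnover may be slow. Meanwhile the activated alkene may lose a proton, and alkene migration toward C9 would erode that centre. Traces of strong acid may also promote carbonyl–ene bonding of C1 to C6, and protodeauration may stall.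

The fallback removes the alkene before any acid is applied and sets out from 10. Epoxidation with 3-chloroperoxybenzoic acid (NaHCO3, CH2Cl2, 0 °C) on the outer face of the (E)-alkene should give the trans-1,10-epoxide of 10, (3R,4S)-4-[2-(benzyloxy)ethyl]-5,6-epoxy-3,5,9,9-tetramethylcyclodecan-1-one F1. With BF3·OEt2 (CH2Cl2, −78 °C) the epoxide should open at the tertiary C10 with inversion and transannular capture by C5. This is the epoxide-initiated closure known from 1(10)-epoxygermacrenes, here ended by the ketone enol, and no alkene is left for a carbonyl–ene reaction. It should give 12-(benzyloxy)-1β-hydroxy-13,14,15,16-tetranor-8βH-labdan-6-one F2. Acylation with PhOC(S)Cl (pyridine, CH2Cl2) gives the O-phenyl thionocarbonate of F2 F3. Barton–McCombie reduction (Bu3SnH, azobisisobutyronitrile, toluene, 80 °C) then returns to the route at 11.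

Step 3. Regiochemical equilibration of the alkenylzirconium may be incomplete. Enantioinduction may be low for a cyclic α-bromo ketone with an α-branched alkenyl partner, and the β,γ-unsaturated ketone may racemise or move into conjugation.

The fallback sets out from 2 and 3 and separates bond formation from stereocontrol. Hydrozirconation–iodination of 2 (Cp2Zr(H)Cl, THF, 50 °C; I2) gives ({[(3E)-4-iodopent-3-en-1-yl]oxy}methyl)benzene F4. Palladium-catalysed α-alkenylation of the lithium enolate of 3 (Pd2(dba)3, P(t-Bu)3, LiN(SiMe3)2, toluene, rt) at the less hindered α-carbon gives rac-2-[(E)-5-(benzyloxy)pent-2-en-2-yl]-5,5-dimethylcyclohexan-1-one F5. Reduction with LiBH(s-Bu)3 (THF, −78 °C) gives the cis-alcohol as a racemate, which is resolved by lipase-catalysed acetylation (enzyme picked from a panel, vinyl acetate). Whichever lipase is taken must leave as the unreacted enantiomer (1S,2S)-2-[(E)-5-(benzyloxy)pent-2-en-2-yl]-5,5-dimethylcyclohexan-1-ol F6. Oxidation with the triacetoxyperiodinane (NaHCO3, CH2Cl2, 0 °C) returns to the route at 7 without touching the α-centre.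

Step 13. The lactol may open too slowly toward the weakly nucleophilic formyl ylide, and the 8α-hydroxyl may add to the enal in an intramolecular oxa-Michael reaction.

The fallback sets out from 17 and carries C14 through the olefination at the ester level. The more nucleophilic ethyl 2-(triphenylphosphoranylidene)propanoate (toluene, 80 °C) should give ethyl (12E)-6α,8α-dihydroxy-15-norlabd-12-en-14-oate F7, a weaker Michael acceptor. Reduction with i-Bu2AlH (CH2Cl2, −78 °C) gives (12E)-15-norlabd-12-ene-6α,8α,14-triol F8. Selective allylic oxidation with MnO2 (CH2Cl2, rt) returns to the route at 19.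

**Further compounds**

F1 | step 6 | trans-1,10-epoxide of 10, (3R,4S)-4-[2-(benzyloxy)ethyl]-5,6-epoxy-3,5,9,9-tetramethylcyclodecan-1-one | c3ccccc3COCC[C@@H]1[C@@]2(C)O[C@@H]2CCC(C)(C)CC(=O)C[C@H]1C
F2 | step 6 | 12-(benzyloxy)-1β-hydroxy-13,14,15,16-tetranor-8βH-labdan-6-one | c3ccccc3COCC[C@@H]1[C@@]2(C)[C@H](O)CCC(C)(C)[C@@H]2C(=O)C[C@H]1C
F3 | step 6 | O-phenyl thionocarbonate of F2 | c3ccccc3COCC[C@@H]1[C@@]2(C)[C@H](OC(=S)Oc4ccccc4)CCC(C)(C)[C@@H]2C(=O)C[C@H]1C
F4 | step 3 | ({[(3E)-4-iodopent-3-en-1-yl]oxy}methyl)benzene | C/C(I)=C\CCOCc1ccccc1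
F5 | step 3 | rac-2-[(E)-5-(benzyloxy)pent-2-en-2-yl]-5,5-dimethylcyclohexan-1-one | O=C1CC(C)(C)CCC1/C(C)=C/CCOCc2ccccc2
F6 | step 3 | (1S,2S)-2-[(E)-5-(benzyloxy)pent-2-en-2-yl]-5,5-dimethylcyclohexan-1-ol | O[C@H]1CC(C)(C)CC[C@H]1/C(C)=C/CCOCc2ccccc2
F7 | step 13 | ethyl (12E)-6α,8α-dihydroxy-15-norlabd-12-en-14-oate | CCOC(=O)/C(C)=C/C[C@@H]1[C@@]2(C)CCCC(C)(C)[C@@H]2[C@@H](O)C[C@@]1(C)O
F8 | step 13 | (12E)-15-norlabd-12-ene-6α,8α,14-triol | OC/C(C)=C/C[C@@H]1[C@@]2(C)CCCC(C)(C)[C@@H]2[C@@H](O)C[C@@]1(C)O
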